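The readings are calculated on assumed constants, and the scatter is random.

Decide the next addition by asking how long free J stands in the flask. Here J and L are the two kinds of end group, D the links and Q the other product.

| flask | J | L | remark | time |
|---|---|---|---|---|
| Friday's | 0.10 M | 0.95 equiv | run made earlier |  |
| Tuesday's | 0.10 M | 1.4 equiv | run made earlier |  |
| blue | 0.10 M | 0.950 equiv | everything together at the start | 12 d |
| green | 0.10 M (fed, over 8.0 d) | 0.950 equiv | all else is in the flask from the start; the feed brings no volume worth counting | 12 d |
| red | 0.10 M | 0.950 equiv (fed, over 20 h) | all else is in the flask from the start; the feed brings no volume worth counting | 12 d |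
| amber | 0.10 M | 0.950 equiv (fed, over 8.0 d) | all else is in the flask from the start; the feed brings no volume worth counting | 12 d |
| grey | 0.10 M | 0.950 equiv (in portions, 2, over 8.0 d) | first portion at the start, last at 8.0 d | 12 d |

Friday's run (percent of the J charged)

| time / d | D / % | Q / % |
|---|---|---|
| 1.25 | 57.6 | 15.7 |
| 2.50 | 64.2 | 22.1 |
| 4.00 | 64.7 | 24.9 |
| 5.00 | 64.4 | 26.9 |
| 6.00 | 62.8 | 28.4 |
| 8.00 | 62.9 | 31.7 |

Tuesday's run (percent of the J charged)

| time / h | D / % | Q / % |
|---|---|---|
| 5.00 | 35.6 | 7.5 |
| 10.0 | 53.6 | 10.2 |
| 15.0 | 61.6 | 14.0 |
| 20.0 | 67.0 | 13.9 |
| 25.0 | 68.8 | 14.2 |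
| 30.0 | 75.0 | 16.4 |

(each reading ± 1 percentage point)

1. the flask that comes out highest in share of D in D plus Q, or "all alike" when all lie within 1.5 percentage points (blue / green / red / amber / grey / all alike)
2. share of D in D plus Q at the end, blue
3. share of D in D plus Q at the end, green
4. share of D in D plus Q at the end, red
5. share of D in D plus Q at the end, amber
6. share of D in D plus Q at the end, grey

- in percentages every species weighs as the J in it: one Q counts as two
- a reading or a percentage of D counts all its forms, free or not

A Q counts as two, so we take J, D and Q to add up to the charge and read free J by subtraction. Between 4.00 d and 8.00 d of Friday's run D stays flat within the scatter, Q gains 6.8 percentage points, and free J, read at those two times, averages 7.90%. That gives 4.65 d for τ, the drain lifetime: the days in which Q gains as much as the free J standing. This treats the drain as pseudo-first-order in J, so Q gained is mean free J times the lifetimes counted.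

Test it on Friday's start, where D is still rising. Free J falls to 26.7% by 1.25 d, an even fall averages 63.3%, and the rule gives Q 17.0% against the reading 15.7%.

Blue has Friday's charge, and Friday's last reading leaves 5.40% of J. Held there to the end, it brings Q to 36.3% and the share to 61.6%. In amber, free J starts at the charge, so an even fall averages about half of it; over 1.72 lifetimes that reckons Q near 86.1%, a rough figure. So we run green next, with J entering slowly, and drop amber.

The forecast also names green, on the ground “keeping J low favours D”. It gives blue 63%, green 70%, red 60%, amber 45%, grey 51%. Our amber reckoning, a share near 13.9%, runs lower than its figure.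

The flasks end at blue 61.3%, green 72.6%, red 58.7%, amber 33.7%, grey 30.2%.

    J + L ⇌ D + X (K = 2.10, k = 0.920 /M/h)
    J + D → Q (k = 0.900 /M/h)
    G ⇌ D, rate k3*(cs3 - [D]) while solid is left; crystals form when [D] > cs3 (solubility = 4.20 mM, k = 0.820 /h)

Green at 12.0 d holds D at 66.0% of the J charged, with crystals G at 61.8% counted in it. The dissolved rest has at that time a half-life of 3.5 d by the turning of J + D into Q, which is short against 12 d. Over green's last 4.00 d, free J goes from 19.9% to 9.09%; taken as an even fall, τ gives a Q gain of 12 points, and Q gained 9.1 points.

Stop green at 8.0 d instead, with free J at 19.9%. An even climb from nothing averages 9.95%, and τ gives Q 17.1%. That flask holds Q 15.8%.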